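**Plan**
- Retrosynthesis: remove the three benzyl ethers; return the C3 CH2OH of the benzofuran to an ester; cut the C7–C8 aldol bond of the open diarylpropanediol and the aryl–CH2C(O) bond next to it; cut O1–C7a and C3–C3a of the dihydrobenzofuran together, to an aryl iodide and a glycidic ester; cut the lactone Cα–CH2Ar bond; open the lactone to a Stobbe half-ester.
- Forward: the butyrolactone ring is made first (Stobbe, asymmetric hydrogenation, reduction/lactonisation), then the α-benzyl group, then the dihydrofuran ring by a palladium/norbornene (3+2) annulation, then the arylacetyl imide, the anti-aldol chain, oxidation-level adjustment and debenzylation.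
- Enabling feature: in the future benzo ring of the benzofuran the iodine sits on C7a, between the C7 methoxy group and a free C–H at C3a; the strained oxirane of the glycidate supplies O1–C2–C3, and its ester makes C3 the electrophilic carbon and later epimerisable.
- Stereochemistry: lactone Cβ from the rhodium hydrogenation, Cα from trans-selective enolate alkylation; benzofuran C2 from the Shi epoxide (retained), C3 by equilibration to trans; both diol centres from the auxiliary-controlled anti-aldol.
- The iodide serves the annulation and the bromide the later enolate arylation; benzyl is the only protecting group.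

Key step: step 10

Remark: the antipodes of (S,S)-Et-DuPhos, the D-fructose-derived ketone and Rh2(R-PTTL)4 are named in the sense expected from their usual stereochemical models; the mirror-image catalyst is to be used if the sense is the opposite.

**Step 1**
Reactants: 1 5-bromovanillin
Product: 2 4-(benzyloxy)-3-bromo-5-methoxybenzaldehyde
Conditions: BnBr, K2CO3, DMF, 60 °C
Reagents that add atoms: benzyl bromide, BrCc1ccccc1
Why: Williamson etherification of the phenoxide; the benzyl ether masks the phenol through all base, hydride and palladium steps and leaves in step 17.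

**Step 2**
Reactants: 2 aldehyde; 3 dimethyl succinate
Product: 4 (E)-4-[4-(benzyloxy)-3-bromo-5-methoxyphenyl]-3-(methoxycarbonyl)but-3-enoic acid
Conditions: NaOMe, MeOH, reflux; then aq. HCl
Reagents that add atoms: none
Why: Stobbe condensation, in which the succinate enolate adds to the aldehyde, the alkoxide lactonises and E1cB opening of the paraconate gives the (E)-alkylidene half-ester with differentiated carboxyls.

**Step 3**
Reactants: 4 half-ester
Product: 5 (R)-4-[4-(benzyloxy)-3-bromo-5-methoxyphenyl]-3-(methoxycarbonyl)butanoic acid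
Conditions: [Rh(cod)((S,S)-Et-DuPhos)]BF4 (1 mol%), H2 (5 bar), NaOMe (0.1 equiv), MeOH, rt
Reagents that add atoms: none
Why: Rhodium–bisphospholane asymmetric hydrogenation of a Stobbe-derived itaconate half-ester, where chelation of the carboxyl groups fixes the alkene on the chiral catalyst, which sets the R centre; aryl bromide and benzyl ether are inert to the homogeneous catalyst.

**Step 4**
Reactants: 5 half-ester
Product: 7 (R)-4-[4-(benzyloxy)-3-bromo-5-methoxybenzyl]dihydrofuran-2(3H)-one, via hydroxy acid 6 (not isolated)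
Conditions: LiBH4, THF, 0 °C to rt; then 2 M HCl, rt
Reagents that add atoms: none
Why: Chemoselective borohydride reduction of the ester beside the unreactive lithium carboxylate, then acid-promoted lactonisation of 6; the stereocentre is not involved.

**Step 5**
Reactants: 8 methyl 4-iodo-3-methoxybenzoate
Product: 9 (4-iodo-3-methoxyphenyl)methanol
Conditions: i-Bu2AlH, CH2Cl2, −78 to 0 °C; Rochelle salt
Reagents that add atoms: none
Why: Hydride reduction of the benzoate to the benzyl alcohol; the aryl iodide is inert to the aluminium hydride at low temperature.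

**Step 6**
Reactants: 9 benzyl alcohol
Product: 10 4-(bromomethyl)-1-iodo-2-methoxybenzene
Conditions: PBr3, CH2Cl2, 0 °C
Reagents that add atoms: phosphorus tribromide, BrP(Br)Br
Why: SN2 bromination of the benzylic alcohol through its phosphite ester.

**Step 7**
Reactants: 7 lactone; 10 benzyl bromide
Product: 11 (3R,4R)-4-[4-(benzyloxy)-3-bromo-5-methoxybenzyl]-3-(4-iodo-3-methoxybenzyl)dihydrofuran-2(3H)-one
Conditions: LiN(SiMe3)2, THF, −78 °C; then 10, −78 to −30 °C
Reagents that add atoms: none
Why: Alkylation of the lactone lithium enolate, which takes the benzyl bromide on the face anti to the β-substituent and so sets the α-centre trans (R) under substrate control; the amide base does not exchange with the aryl halides.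

**Step 8**
Reactants: 12 4-(benzyloxy)-3-methoxybenzaldehyde; 13 trimethyl phosphonoacetate
Product: 14 methyl (E)-3-[4-(benzyloxy)-3-methoxyphenyl]acrylate
Conditions: NaOMe, MeOH/THF, 0 °C to rt
Reagents that add atoms: none
Why: Horner–Wadsworth–Emmons olefination, E-selective through the stabilised phosphonate anion.

**Step 9**
Reactants: 14 cinnamate
Product: 15 methyl (2S,3R)-3-[4-(benzyloxy)-3-methoxyphenyl]oxirane-2-carboxylate (trans)
Conditions: D-fructose-derived diacetate ketone (1,2-O-isopropylidene-4,5-di-O-acetyl-β-D-erythro-2,3-hexodiulo-2,6-pyranose, 0.3 equiv), KHSO5 (Oxone), NaHCO3, Bu4NHSO4, MeCN/aq. Na2(EDTA), 0 °C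
Reagents that add atoms: potassium peroxymonosulfate, [K+].[O-]S(=O)(=O)OO
Why: Shi asymmetric epoxidation of a trans-cinnamate by the chiral dioxirane through a spiro transition state; oxygen transfer is concerted, so the trans geometry is kept and the catalyst sets both centres (2S,3R).

**Step 10**
Reactants: 11 aryl iodide lactone; 15 glycidic ester (1.5 equiv)
Product: 17 methyl (2S,3S)-trans-2-aryl-2,3-dihydrobenzofuran-3-carboxylate carrying the lactone at C5, via cis ester 16 (not isolated)
Conditions: Pd(OAc)2 (10 mol%), RuPhos (20 mol%), isopropyl 5-norbornene-2-carboxylate (0.5 equiv), Cs2CO3 (1.5 equiv), 1,4-dioxane, 90 °C; then DBU (0.5 equiv), 40 °C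
Reagents that add atoms: none
Why: Proposed new method: oxidative addition of the aryl iodide to zerovalent palladium, norbornene insertion and ortho C–H palladation give the aryl-norbornyl palladacycle of divalent palladium, which opens the oxirane of 15 by SN2-type oxidative addition at the ester-bearing carbon (inversion, ring strain released) to tetravalent palladium, and aryl–alkyl reductive elimination, norbornene extrusion by β-carbon elimination and C–O reductive elimination from the aryl palladium alkoxide follow. The closest known reaction type is the palladium/norbornene (Catellani-type) annulation of ortho-substituted aryl iodides with terminal epoxides to 2-substituted 2,3-dihydrobenzofurans, here extended to a 2,3-disubstituted glycidic ester. The dihydrofuran ring closes by C(aryl)–O reductive elimination from a six-membered oxapalladacycle, a formal (3+2) union of the O–C–C unit of the oxirane with the ipso and ortho carbons. C2 keeps the configuration of the benzylic epoxide carbon, whose C–O bond is never broken; C3 is first formed cis by inversion (16) and is then set trans by base equilibration of the ester α-centre, so its outcome is thermodynamic. The step needs attack at the α-carbon and not the benzylic one, which the adjacent carbonyl should favour for a soft, electron-rich metal nucleophile (as soft organocopper nucleophiles do with glycidic esters); it needs a single ortho functionalisation, which the ortho-methoxy group secures by blocking the second ortho position and enabling norbornene extrusion; and it needs iodide-over-bromide selectivity, which rests on the much faster oxidative addition of the iodide beside the electron-rich, alkoxy-flanked bromide.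

**Step 11**
Reactants: 18 (S)-3-acetyl-4-benzyloxazolidin-2-one
Product: 19 (S)-4-benzyl-3-[1-(trimethylsilyloxy)vinyl]oxazolidin-2-one
Conditions: Me3SiOTf, Et3N, CH2Cl2, 0 °C
Reagents that add atoms: trimethylsilyl triflate, C[Si](C)(C)OS(=O)(=O)C(F)(F)F
Why: Soft enolisation and O-silylation of the imide gives the silyl ketene N,O-acetal needed for a base-free arylation.

**Step 12**
Reactants: 17 aryl bromide; 19 silyl ketene N,O-acetal (2 equiv)
Product: 20 arylacetyl imide (17 with Br replaced by CH2C(=O)N of the (S)-4-benzyloxazolidin-2-one)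
Conditions: Pd(dba)2 (5 mol%), P(t-Bu)3 (10 mol%), ZnF2 (0.6 equiv), DMF, 80 °C
Reagents that add atoms: none
Why: Palladium-catalysed α-arylation of an imide silyl enolate with an aryl bromide under ZnF2 activation (transmetalation to an arylpalladium enolate, then C–C reductive elimination); the near-neutral conditions spare the lactone and the epimerisable ester, and no stereocentre is formed.

**Step 13**
Reactants: 20 imide; 12 4-(benzyloxy)-3-methoxybenzaldehyde (1.3 equiv)
Product: 22 anti-aldol adduct (2R,3S in the propanoyl chain), via silyl ether 21 (not isolated)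
Conditions: MgCl2 (0.2 equiv), Et3N, Me3SiCl, EtOAc, rt; then 1 M HCl/THF, 0 °C
Reagents that add atoms: none
Why: Evans-type MgCl2-catalysed direct anti-aldol, in which the chelated (Z)-magnesium enolate adds to the aldehyde through a boat transition state on the face opposite the auxiliary benzyl group (sets the α-centre) with anti topology (sets the carbinol centre), while silylation of the aldolate to 21 drives turnover and blocks retro-aldol.

**Step 14**
Reactants: 22 aldol adduct
Product: 23 (1S,2S)-1,3-diol (imide reduced to CH2OH, auxiliary removed)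
Conditions: NaBH4, THF/H2O (3:1), 0 °C to rt
Reagents that add atoms: none
Why: Borohydride reduction of the activated imide carbonyl releases the auxiliary and gives the primary alcohol, while the less electrophilic methyl ester and γ-lactone are left; the cold, weakly basic medium should avoid retro-aldol and does not touch the stereocentres.

**Step 15**
Reactants: 23 diol methyl ester
Product: 24 dihydrobenzofuran-3-carboxylic acid
Conditions: Me3SnOH (6 equiv), 1,2-dichloroethane, 80 °C; then 1 M HCl wash
Reagents that add atoms: trimethyltin hydroxide, C[Sn](C)(C)O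
Why: Me3SnOH-mediated hydrolysis of the methyl ester under nearly neutral conditions, chosen because hydroxide could open the dihydrobenzofuran by β-elimination of the phenoxide from the ester enolate; the acid wash frees the carboxylic acid and keeps the γ-lactone closed.

**Step 16**
Reactants: 24 acid
Product: 25 tri-O-benzyl triol (C3 CH2OH installed)
Conditions: BH3·SMe2 (4 equiv), THF, 0 °C to rt; MeOH quench
Reagents that add atoms: none
Why: Chemoselective borane reduction of the carboxylic acid through its acyloxyborane, which is much faster than reduction of the lactone; the hydroxyl groups are only borylated and are freed on methanolysis.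

**Step 17**
Reactants: 25 tri-O-benzyl triol
Product: 26 target CNP0199264.2
Conditions: H2 (1 atm), Pd/C (10%), EtOAc/EtOH, rt, monitored
Reagents that add atoms: none
Why: Hydrogenolysis of the three aryl benzyl ethers, which cleave faster than the benzylic alcohol and the cyclic benzylic ether under neutral conditions and short reaction time.

**Compound list**
1 | 5-bromovanillin (3-bromo-4-hydroxy-5-methoxybenzaldehyde) | O=Cc1cc(Br)c(O)c(OC)c1 | starting material
2 | 4-(benzyloxy)-3-bromo-5-methoxybenzaldehyde | O=Cc1cc(Br)c(OCc2ccccc2)c(OC)c1 | intermediate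
3 | dimethyl succinate | COC(=O)CCC(=O)OC | starting material
4 | (E)-4-[4-(benzyloxy)-3-bromo-5-methoxyphenyl]-3-(methoxycarbonyl)but-3-enoic acid | COC(=O)/C(CC(=O)O)=C/c1cc(Br)c(OCc2ccccc2)c(OC)c1 | intermediate
5 | (R)-4-[4-(benzyloxy)-3-bromo-5-methoxyphenyl]-3-(methoxycarbonyl)butanoic acid | COC(=O)[C@@H](CC(=O)O)Cc1cc(Br)c(OCc2ccccc2)c(OC)c1 | intermediate
6 | (R)-4-[4-(benzyloxy)-3-bromo-5-methoxyphenyl]-3-(hydroxymethyl)butanoic acid (not isolated) | OC[C@@H](CC(=O)O)Cc1cc(Br)c(OCc2ccccc2)c(OC)c1 | intermediate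
7 | (R)-4-[4-(benzyloxy)-3-bromo-5-methoxybenzyl]dihydrofuran-2(3H)-one | COc1cc(C[C@H]2COC(=O)C2)cc(Br)c1OCc1ccccc1 | intermediate
8 | methyl 4-iodo-3-methoxybenzoate | COC(=O)c1ccc(I)c(OC)c1 | starting material
9 | (4-iodo-3-methoxyphenyl)methanol | OCc1ccc(I)c(OC)c1 | intermediate
10 | 4-(bromomethyl)-1-iodo-2-methoxybenzene | BrCc1ccc(I)c(OC)c1 | intermediate
11 | (3R,4R)-4-[4-(benzyloxy)-3-bromo-5-methoxybenzyl]-3-(4-iodo-3-methoxybenzyl)dihydrofuran-2(3H)-one | COc1cc(C[C@H]2COC(=O)[C@@H]2Cc2ccc(I)c(OC)c2)cc(Br)c1OCc1ccccc1 | intermediate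
12 | 4-(benzyloxy)-3-methoxybenzaldehyde | O=Cc1ccc(OCc2ccccc2)c(OC)c1 | starting material
13 | trimethyl phosphonoacetate | COC(=O)CP(=O)(OC)OC | starting material
14 | methyl (E)-3-[4-(benzyloxy)-3-methoxyphenyl]acrylate | COC(=O)/C=C/c1ccc(OCc2ccccc2)c(OC)c1 | intermediate
15 | methyl (2S,3R)-3-[4-(benzyloxy)-3-methoxyphenyl]oxirane-2-carboxylate | COC(=O)[C@H]1O[C@@H]1c1ccc(OCc2ccccc2)c(OC)c1 | intermediate
16 | methyl (2S,3R)-cis-2-[4-(benzyloxy)-3-methoxyphenyl]-5-({(3R,4R)-4-[4-(benzyloxy)-3-bromo-5-methoxybenzyl]-2-oxotetrahydrofuran-3-yl}methyl)-7-methoxy-2,3-dihydrobenzofuran-3-carboxylate (not isolated) | COc1cc(C[C@H]2COC(=O)[C@@H]2Cc2cc(OC)c3c(c2)[C@@H](C(=O)OC)[C@@H](c2ccc(OCc4ccccc4)c(OC)c2)O3)cc(Br)c1OCc1ccccc1 | intermediate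
17 | (2S,3S)-trans isomer of 16 | COc1cc(C[C@H]2COC(=O)[C@@H]2Cc2cc(OC)c3c(c2)[C@H](C(=O)OC)[C@@H](c2ccc(OCc4ccccc4)c(OC)c2)O3)cc(Br)c1OCc1ccccc1 | intermediate
18 | (S)-3-acetyl-4-benzyloxazolidin-2-one | CC(=O)N1[C@@H](Cc2ccccc2)COC1=O | starting material
19 | (S)-4-benzyl-3-[1-(trimethylsilyloxy)vinyl]oxazolidin-2-one | C=C(O[Si](C)(C)C)N1[C@@H](Cc2ccccc2)COC1=O | intermediate
20 | 17 with Br replaced by 2-[(S)-4-benzyl-2-oxooxazolidin-3-yl]-2-oxoethyl | COc1cc(C[C@H]2COC(=O)[C@@H]2Cc2cc(OC)c3c(c2)[C@H](C(=O)OC)[C@@H](c2ccc(OCc4ccccc4)c(OC)c2)O3)cc(CC(=O)N2[C@@H](Cc3ccccc3)COC2=O)c1OCc1ccccc1 | intermediate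
21 | O-trimethylsilyl ether of 22 (not isolated) | COc1cc(C[C@H]2COC(=O)[C@@H]2Cc2cc(OC)c3c(c2)[C@H](C(=O)OC)[C@@H](c2ccc(OCc4ccccc4)c(OC)c2)O3)cc([C@@H](C(=O)N2[C@@H](Cc3ccccc3)COC2=O)[C@H](O[Si](C)(C)C)c2ccc(OCc3ccccc3)c(OC)c2)c1OCc1ccccc1 | intermediate
22 | anti-aldol adduct: 20 bearing at the imide α-carbon (R) an (S)-hydroxy[4-(benzyloxy)-3-methoxyphenyl]methyl group | COc1cc(C[C@H]2COC(=O)[C@@H]2Cc2cc(OC)c3c(c2)[C@H](C(=O)OC)[C@@H](c2ccc(OCc4ccccc4)c(OC)c2)O3)cc([C@@H](C(=O)N2[C@@H](Cc3ccccc3)COC2=O)[C@H](O)c2ccc(OCc3ccccc3)c(OC)c2)c1OCc1ccccc1 | intermediate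
23 | diol: 17 with Br replaced by (1S,2S)-1-[4-(benzyloxy)-3-methoxyphenyl]-1,3-dihydroxypropan-2-yl | COc1cc(C[C@H]2COC(=O)[C@@H]2Cc2cc(OC)c3c(c2)[C@H](C(=O)OC)[C@@H](c2ccc(OCc4ccccc4)c(OC)c2)O3)cc([C@@H](CO)[C@H](O)c2ccc(OCc3ccccc3)c(OC)c2)c1OCc1ccccc1 | intermediate
24 | (2S,3S)-dihydrobenzofuran-3-carboxylic acid corresponding to 23 | COc1cc(C[C@H]2COC(=O)[C@@H]2Cc2cc(OC)c3c(c2)[C@H](C(=O)O)[C@@H](c2ccc(OCc4ccccc4)c(OC)c2)O3)cc([C@@H](CO)[C@H](O)c2ccc(OCc3ccccc3)c(OC)c2)c1OCc1ccccc1 | intermediate
25 | tri-O-benzyl ether of the target ((2S,3R)-3-hydroxymethyl dihydrobenzofuran) | COc1cc(C[C@H]2COC(=O)[C@@H]2Cc2cc(OC)c3c(c2)[C@H](CO)[C@@H](c2ccc(OCc4ccccc4)c(OC)c2)O3)cc([C@@H](CO)[C@H](O)c2ccc(OCc3ccccc3)c(OC)c2)c1OCc1ccccc1 | intermediate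
26 | CNP0199264.2 | COc1cc([C@@H](O)[C@H](CO)c2cc(C[C@H]3COC(=O)[C@@H]3Cc3cc(OC)c4c(c3)[C@H](CO)[C@@H](c3ccc(O)c(OC)c3)O4)cc(OC)c2O)ccc1O | target

**Count**
Total steps: 17. Longest linear sequence: 12 steps (steps 1–4, 7, 10, 12–17, from 1).

**Steps most likely to fail**

Step 10. What may go wrong: opening of the oxirane at the benzylic carbon (wrong regiochemistry), palladium-induced isomerisation of the epoxide, slow C–O reductive elimination, competing oxidative addition at the aryl bromide, or base-induced opening of the product by β-elimination of the phenoxide. The fallback uses known chemistry (rhodium carbenoid C–H insertion), sets out from 7 and comes back at 16, which DBU epimerises to 17. Commercial 5-allylvanillin F1 is etherified with 4-(benzyloxy)-3-methoxybenzyl alcohol (PPh3, DIAD, Mitsunobu) to aldehyde F2, reduced with NaBH4 to benzyl alcohol F3 and converted with PBr3 into benzyl bromide F4. The lithium enolate of 7 is alkylated with F4 as in step 7 to trans-lactone F5. The allyl group is cleaved (OsO4 cat., NaIO4, 2,6-lutidine) to arylacetaldehyde F6, oxidised (NaClO2, NaH2PO4, 2-methyl-2-butene, Pinnick) to arylacetic acid F7 and esterified (Me3SiCHN2, MeOH) to methyl ester F8. Diazo transfer (p-acetamidobenzenesulfonyl azide, DBU) gives aryldiazoacetate F9. Its Rh2(R-PTTL)4-catalysed intramolecular 1,5 C–H insertion into the benzylic ether CH2 should give cis ester 16.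

Step 13. What may go wrong: erosion of the anti/syn ratio through reversible aldolisation or epimerisation of the acidic α-aryl centre under the amine base, and low conversion with the electron-rich aldehyde. The fallback sets out from 20 and comes back at 22. The imide is enolised stoichiometrically (Bu2BOTf, i-Pr2NEt, CH2Cl2, −78 °C) to the (Z)-boron enolate F12. This is added to aldehyde 12 precomplexed with Et2AlCl, so that the addition runs through an open transition state with an externally activated aldehyde instead of the catalytic closed one, a mode known to turn chiral imide boron enolates anti-selective on the same enolate face. H2O2 work-up follows.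

Step 12. What may go wrong: slow oxidative addition at the hindered, electron-rich bromide, and protodesilylation or double arylation of the acetyl-derived ketene acetal. The fallback sets out from 17 and comes back at 20. Pd(dba)2/P(t-Bu)3-catalysed coupling with the Reformatsky reagent BrZnCH2CO2t-Bu gives tert-butyl arylacetate F10. CF3CO2H in CH2Cl2 at 0 °C gives arylacetic acid F11. The mixed anhydride (t-BuCOCl, Et3N) is then coupled with (S)-4-benzyloxazolidin-2-one and LiCl to give 20.

**Further compounds**
F1 | step 10 | 5-allylvanillin (3-allyl-4-hydroxy-5-methoxybenzaldehyde) | C=CCc1cc(C=O)cc(OC)c1O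
F2 | step 10 | 3-allyl-4-{[4-(benzyloxy)-3-methoxybenzyl]oxy}-5-methoxybenzaldehyde | C=CCc1cc(C=O)cc(OC)c1OCc1ccc(OCc2ccccc2)c(OC)c1
F3 | step 10 | (3-allyl-4-{[4-(benzyloxy)-3-methoxybenzyl]oxy}-5-methoxyphenyl)methanol | C=CCc1cc(CO)cc(OC)c1OCc1ccc(OCc2ccccc2)c(OC)c1
F4 | step 10 | 1-allyl-2-{[4-(benzyloxy)-3-methoxybenzyl]oxy}-5-(bromomethyl)-3-methoxybenzene | C=CCc1cc(CBr)cc(OC)c1OCc1ccc(OCc2ccccc2)c(OC)c1
F5 | step 10 | (3R,4R)-3-(3-allyl-4-{[4-(benzyloxy)-3-methoxybenzyl]oxy}-5-methoxybenzyl)-4-[4-(benzyloxy)-3-bromo-5-methoxybenzyl]dihydrofuran-2(3H)-one | COc1cc(C[C@H]2COC(=O)[C@@H]2Cc2cc(CC=C)c(OCc3ccc(OCc4ccccc4)c(OC)c3)c(OC)c2)cc(Br)c1OCc1ccccc1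
F6 | step 10 | arylacetaldehyde from F5 (allyl replaced by CH2CHO) | COc1cc(C[C@H]2COC(=O)[C@@H]2Cc2cc(CC=O)c(OCc3ccc(OCc4ccccc4)c(OC)c3)c(OC)c2)cc(Br)c1OCc1ccccc1
F7 | step 10 | arylacetic acid from F6 | COc1cc(C[C@H]2COC(=O)[C@@H]2Cc2cc(CC(=O)O)c(OCc3ccc(OCc4ccccc4)c(OC)c3)c(OC)c2)cc(Br)c1OCc1ccccc1
F8 | step 10 | methyl arylacetate from F7 | COc1cc(C[C@H]2COC(=O)[C@@H]2Cc2cc(CC(=O)OC)c(OCc3ccc(OCc4ccccc4)c(OC)c3)c(OC)c2)cc(Br)c1OCc1ccccc1
F9 | step 10 | methyl aryldiazoacetate from F8 | COc1cc(C[C@H]2COC(=O)[C@@H]2Cc2cc(C(=[N+]=[N-])C(=O)OC)c(OCc3ccc(OCc4ccccc4)c(OC)c3)c(OC)c2)cc(Br)c1OCc1ccccc1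
F10 | step 12 | tert-butyl arylacetate (17 with Br replaced by CH2CO2t-Bu) | COc1cc(C[C@H]2COC(=O)[C@@H]2Cc2cc(OC)c3c(c2)[C@H](C(=O)OC)[C@@H](c2ccc(OCc4ccccc4)c(OC)c2)O3)cc(CC(=O)OC(C)(C)C)c1OCc1ccccc1
F11 | step 12 | arylacetic acid (17 with Br replaced by CH2CO2H) | COc1cc(C[C@H]2COC(=O)[C@@H]2Cc2cc(OC)c3c(c2)[C@H](C(=O)OC)[C@@H](c2ccc(OCc4ccccc4)c(OC)c2)O3)cc(CC(=O)O)c1OCc1ccccc1
F12 | step 13 | (Z)-dibutylboron enolate of 20 (not isolated) | COc1cc(C[C@H]2COC(=O)[C@@H]2Cc2cc(OC)c3c(c2)[C@H](C(=O)OC)[C@@H](c2ccc(OCc4ccccc4)c(OC)c2)O3)cc(/C=C(\OB(CCCC)CCCC)N2[C@@H](Cc3ccccc3)COC2=O)c1OCc1ccccc1
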